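Everything rests on cutting C6–C7, the bond that joins the side chain to the six-membered ring. The feature exploited is that ring's C1/C2 cis-diol beside the methyl-bearing C3, together with C7 standing on C6 cis to O1: an enzymatic arene cis-dihydrodiol supplies C1–C6, and C7 is delivered from O1. One silicon-tethered vinyl radical cyclisation forms C6–C7, closes a cis-fused oxasilolane, sets C6 and leaves C3=C4 for the later epoxide. Its precursor is (1R,2S)-3-methylcyclohexa-3,5-diene-1,2-diol carrying a (1-bromovinyl)dimethylsilyl group on O1 and TBS on O2. Tamao oxidation, Ni/Cr coupling, acylations and two epoxidations then complete the target.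

Key step: step 5

Remark: atoms carry bisabolane-type locants throughout: ring C1 (angelate), C2 (acetate), C3 (methyl)/C4 (ring epoxide), C5, C6; side chain C7 (with methylene carbon C14), C8 (angelate), C9, C10/C11 (side-chain epoxide); O1 and O2 are the oxygens on C1 and C2.

Step 1
Reactants: 1 4-iodotoluene
Product: 2 (1S,2S)-3-iodo-6-methylcyclohexa-3,5-diene-1,2-diol
Conditions: Pseudomonas putida UV4 whole cells (toluene dioxygenase), glucose, pH 7 phosphate buffer, air, 30 °C; EtOAc extraction, recrystallisation
Reagents that add atoms: dioxygen, O=O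
Why: Enzymatic arene cis-dihydroxylation by the Rieske non-haem iron toluene dioxygenase should add both atoms of O2 to one face of the ring bond next to the larger iodine substituent, which fixes the regiochemistry and both carbinol centres (the later C1 and C2), while the mutant strain lacks the diol dehydrogenase so that the diol accumulates.

Step 2
Reactants: 2 (1S,2S)-3-iodo-6-methylcyclohexa-3,5-diene-1,2-diol
Product: 3 (1R,2S)-3-methylcyclohexa-3,5-diene-1,2-diol
Conditions: H2 (1 atm, stopped at 1 equiv), Pd/C, NaOAc, MeOH, rt
Reagents that add atoms: none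
Why: Palladium-catalysed hydrogenolysis of the weak vinylic C–I bond should outpace hydrogenation of the diene, the released iodide moderating the catalyst and the acetate buffering HI, so the iodine that steered the enzyme is removed without touching a stereocentre and the methyl cis-dihydrodiol of the configuration opposite to that formed from toluene itself results.

Step 3
Reactants: 4 chlorodimethylvinylsilane
Product: 6 (1-bromovinyl)chlorodimethylsilane, via dibromide 5 (not isolated)
Conditions: Br2, CH2Cl2, −78 °C → rt; then quinoline, 100 °C; distillation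
Reagents that add atoms: bromine, BrBr
Why: Electrophilic bromine addition to the vinylsilane followed by amine-mediated E2 dehydrobromination, in which the acidic hydrogen α to silicon and bromine leaves with the β-bromide, is the standard bromination–dehydrobromination route to α-bromovinylsilanes, and a tertiary aromatic amine leaves the Si–Cl bond intact.

Step 4
Reactants: 3 (1R,2S)-3-methylcyclohexa-3,5-diene-1,2-diol; 6 (1-bromovinyl)chlorodimethylsilane
Product: 8 O1-[(1-bromovinyl)dimethylsilyl] O2-TBS bis-ether of diol 3, via mono-silyl ether 7 (not isolated)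
Conditions: 6 (1.0 equiv), Et3N, DMAP (cat.), CH2Cl2, −78 °C; then TBSOTf, −78 → 0 °C; chromatography on Et3N-deactivated silica
Reagents that add atoms: tert-butyldimethylsilyl trifluoromethanesulfonate, CC(C)(C)[Si](C)(C)OS(=O)(=O)C(F)(F)F
Why: Kinetic O-silylation should take the C1 hydroxyl, which is flanked by the unsubstituted C6–H and is less hindered than the C2 hydroxyl next to the methyl-bearing C3, and capping O2 with the silyl triflate in the same flask stops the small silyl group from migrating between the cis oxygens; no stereocentre changes.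

Step 5
Reactants: 8 O1-[(1-bromovinyl)dimethylsilyl] O2-TBS bis-ether of diol 3
Product: 9 cis-fused 3-methylene-1,2-oxasilolane on the 3-methylcyclohex-3-ene ring (C7 alkenylsilane, O2-TBS)
Conditions: Bu3SnH (1.3 equiv, slow addition), AIBN (cat.), PhH, 80 °C, 0.01 M
Reagents that add atoms: none
Why: The tin radical abstracts the vinylic bromine of 8, the σ-type α-silylvinyl radical at C7 adds to the diene terminus C6, and the resulting C3–C4–C5 allyl radical takes hydrogen from Bu3SnH at C5; this is the known silicon-tethered radical cyclisation of (1-bromovinyl)silyl ethers of allylic alcohols, applied here to a dienol. The one ring formed, the 1,2-oxasilolane (O1, Si, C7, C6, C1), closes in the 5-exo-trig mode. The one new stereocentre, C6, is controlled by C1 through the tether, because a five-membered ring spanning O1 and C6 can only be cis-fused to the carbocycle, so C7 lands on the face of O1. The step needs 5-exo over 6-endo closure and hydrogen transfer at C5 instead of C3: only attack at C6 gives a delocalised radical, that allyl radical has no reason to rearrange to the ring-expanded isomer, and C5 is the unhindered terminus whose reduction leaves the more stable trisubstituted C3=C4 alkene, while C3 is shielded by its methyl group and the neighbouring TBS ether. Dilution and slow hydride addition should suppress dimerisation of the diene, and the very fast closure onto a diene should outrun direct reduction of the vinyl radical.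

Step 6
Reactants: 9 cis-fused 3-methylene-1,2-oxasilolane
Product: 10 cis β-hydroxy methyl ketone (C6 acetyl, C1 OH, C2 OTBS)
Conditions: 30% H2O2, KF, KHCO3, THF/MeOH, rt
Reagents that add atoms: hydrogen peroxide, OO
Why: Tamao oxidation of the fluoride-activated alkoxy(alkenyl)silane moves C7 from silicon to oxygen with retention, the enol tautomerises to the methyl ketone (C14 becomes CH3) and O1 is set free, and the mild bicarbonate medium should leave the cis C6 centre unepimerised.

Step 7
Reactants: 10 cis β-hydroxy methyl ketone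
Product: 11 O1-TES ether of ketone 10
Conditions: TESOTf, 2,6-lutidine, CH2Cl2, −78 °C
Reagents that add atoms: triethylsilyl trifluoromethanesulfonate, CC[Si](CC)(CC)OS(=O)(=O)C(F)(F)F
Why: Low-temperature silylation of a β-hydroxy ketone with a silyl triflate and a hindered pyridine base is standard and masks O1, so that the next step meets neither an alkoxide (retro-aldol) nor a free hydroxyl.

Step 8
Reactants: 11 O1-TES ether of ketone 10
Product: 13 C7 enol triflate, via potassium enolate 12 (not isolated)
Conditions: KN(SiMe3)2, THF, −78 °C; then PhNTf2, −78 → −40 °C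
Reagents that add atoms: N-phenylbis(trifluoromethanesulfonimide), O=S(=O)(N(c1ccccc1)S(=O)(=O)C(F)(F)F)C(F)(F)F
Why: Kinetic deprotonation of a methyl ketone by a bulky amide base occurs at the methyl group (C14) and not at the tertiary C6–H, so O-triflation of the enolate should give the terminal enol triflate without epimerising C6 or eliminating the β-silyloxy group.

Step 9
Reactants: 14 4-methylpent-3-en-1-ol
Product: 15 4-methylpent-3-enal
Conditions: Dess–Martin periodinane, NaHCO3, CH2Cl2, 0 °C; filtered solution used at once
Reagents that add atoms: none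
Why: Buffered Dess–Martin oxidation is neutral and fast, which should deliver the β,γ-unsaturated aldehyde without shifting the alkene into conjugation.

Step 10
Reactants: 13 C7 enol triflate; 15 4-methylpent-3-enal
Product: 16 (8S)-allylic alcohol (O1-TES, O2-TBS)
Conditions: CrCl2 (4 equiv), chiral oxazoline–sulfonamide ligand (N-[2-(4-isopropyl-4,5-dihydrooxazol-2-yl)-6-methylphenyl]methanesulfonamide, enantiomer chosen for Re-face attack), Et3N, THF, rt; then NiCl2 (cat.), 13 and 15, rt
Reagents that add atoms: none
Why: In the Nozaki–Hiyama–Kishi coupling, zerovalent nickel (formed from NiCl2 by divalent chromium) inserts into the C–OTf bond, the alkenyl group passes to trivalent chromium and adds only to the aldehyde, and the sulfonamide ligand on chromium should direct the attack to the Re face of the aldehyde, which sets C8 as S (to be confirmed by Mosher ester analysis).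

Step 11
Reactants: 16 (8S)-allylic alcohol (O1-TES, O2-TBS)
Product: 17 C1,C8-diol (O2-TBS)
Conditions: PPTS (cat.), MeOH, 0 °C → rt
Reagents that add atoms: none
Why: Mild acid-catalysed methanolysis cleaves a secondary TES ether far faster than the hindered secondary TBS ether, which frees exactly the two hydroxyls that are to carry the same ester.

Step 12
Reactants: 17 C1,C8-diol (O2-TBS)
Product: 18 C1,C8-bis-angelate (O2-TBS)
Conditions: angelic acid, 2,4,6-trichlorobenzoyl chloride, Et3N, PhMe, rt; then 17, PhMe, 80 °C (no DMAP)
Reagents that add atoms: angelic acid, OC(=O)/C(C)=C\C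
Why: Yamaguchi-type esterification through the mixed trichlorobenzoic anhydride, run hot in toluene without a nucleophilic catalyst, is the established way to acylate hindered alcohols with angelic acid while avoiding the addition–elimination pathway that turns the Z acid into the E (tiglate) isomer.

Step 13
Reactants: 18 C1,C8-bis-angelate (O2-TBS)
Product: 19 C2 allylic alcohol (C1,C8-bis-angelate)
Conditions: HF·pyridine, pyridine, THF, 0 °C → rt
Reagents that add atoms: none
Why: Buffered, weakly acidic fluoride desilylation removes the TBS ether without ever forming a free alkoxide, so the cis-vicinal angelate on O1 should not migrate to O2.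

Step 14
Reactants: 19 C2 allylic alcohol (C1,C8-bis-angelate)
Product: 20 C3–C4 epoxy alcohol (epoxide cis to the C2 hydroxyl)
Conditions: VO(acac)2 (cat.), t-BuOOH, CH2Cl2, 0 °C → rt
Reagents that add atoms: tert-butyl hydroperoxide, CC(C)(C)OO
Why: In the hydroxyl-directed vanadium-catalysed epoxidation the peroxide is delivered from the vanadium alkoxide of O2 to the face of C3=C4 that carries that oxygen, which sets C3 and C4 syn to O2, O1 and C7, and the C7=C14 and C10=C11 alkenes, which lack a free allylic hydroxyl, should stay untouched.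

Step 15
Reactants: 20 C3–C4 epoxy alcohol
Product: 21 C2 acetate (ring epoxide, both angelates, C10=C11 alkene)
Conditions: Ac2O, DMAP (cat.), pyridine, CH2Cl2, 0 °C → rt
Reagents that add atoms: acetic anhydride, CC(=O)OC(C)=O
Why: DMAP-catalysed acetylation of the remaining secondary hydroxyl is mild enough for the epoxide and the angelates and changes no stereocentre.

Step 16
Reactants: 21 C2 acetate
Product: 22 CNP0316628.1 (target)
Conditions: L-fructose-derived Shi ketone (enantiomer of the usual D-fructose catalyst, 0.3 equiv), Oxone (2KHSO5·KHSO4·K2SO4), K2CO3, Bu4NHSO4, Na2B4O7/Na2EDTA buffer, MeCN/CH2(OMe)2, 0 °C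
Reagents that add atoms: potassium peroxymonosulfate (active part of Oxone), [K+].[O-]S(=O)(=O)OO
Why: In the Shi epoxidation the chiral dioxirane attacks the electron-rich trisubstituted C10=C11 alkene through a spiro transition state well before the ester-deactivated C7=C14 alkene or the electron-poor angelates, and the L-series ketone should set C10 as S by reagent control.

Compound list
1 | 4-iodotoluene | Cc1ccc(I)cc1 | starting material
2 | (1S,2S)-3-iodo-6-methylcyclohexa-3,5-diene-1,2-diol (cis-diol next to the C–I carbon) | IC1=CC=C(C)[C@H](O)[C@@H]1O | intermediate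
3 | (1R,2S)-3-methylcyclohexa-3,5-diene-1,2-diol (cis) | C1=CC=C(C)[C@H](O)[C@@H]1O | intermediate
4 | chlorodimethylvinylsilane | C=C[Si](C)(C)Cl | starting material
5 | chloro(1,2-dibromoethyl)dimethylsilane (racemic) | C[Si](C)(Cl)C(Br)CBr | intermediate
6 | (1-bromovinyl)chlorodimethylsilane | C=C(Br)[Si](C)(C)Cl | intermediate
7 | (1S,6R)-6-{[(1-bromovinyl)dimethylsilyl]oxy}-2-methylcyclohexa-2,4-dien-1-ol (diol 3 silylated on O1 only) | C1=CC=C(C)[C@H](O)[C@@H]1O[Si](C)(C)C(Br)=C | intermediate
8 | tert-butyl({(1S,6R)-6-{[(1-bromovinyl)dimethylsilyl]oxy}-2-methylcyclohexa-2,4-dien-1-yl}oxy)dimethylsilane (diol 3 with the bromovinylsilyl group on O1 and TBS on O2) | C1=CC=C(C)[C@H](O[Si](C)(C)C(C)(C)C)[C@@H]1O[Si](C)(C)C(Br)=C | intermediate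
9 | (3aR,7S,7aR)-7-[(tert-butyldimethylsilyl)oxy]-2,2,6-trimethyl-3-methylene-2,3,3a,4,7,7a-hexahydrobenzo[d][1,2]oxasilole (cis ring fusion; O1, O2 and C7 on one face) | C=C1[C@@H]2CC=C(C)[C@H](O[Si](C)(C)C(C)(C)C)[C@@H]2O[Si]1(C)C | intermediate
10 | 1-[(1R,5S,6R)-5-[(tert-butyldimethylsilyl)oxy]-6-hydroxy-4-methylcyclohex-3-en-1-yl]ethan-1-one (acetyl, OH and OTBS all cis) | CC(=O)[C@@H]1CC=C(C)[C@H](O[Si](C)(C)C(C)(C)C)[C@@H]1O | intermediate
11 | 1-[(1R,5S,6R)-5-[(tert-butyldimethylsilyl)oxy]-4-methyl-6-[(triethylsilyl)oxy]cyclohex-3-en-1-yl]ethan-1-one | CC(=O)[C@@H]1CC=C(C)[C@H](O[Si](C)(C)C(C)(C)C)[C@@H]1O[Si](CC)(CC)CC | intermediate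
12 | potassium enolate of 11 (enolate towards C14) | C=C([O-])[C@@H]1CC=C(C)[C@H](O[Si](C)(C)C(C)(C)C)[C@@H]1O[Si](CC)(CC)CC.[K+] | intermediate
13 | 1-[(1R,5S,6R)-5-[(tert-butyldimethylsilyl)oxy]-4-methyl-6-[(triethylsilyl)oxy]cyclohex-3-en-1-yl]vinyl trifluoromethanesulfonate | C=C(OS(=O)(=O)C(F)(F)F)[C@@H]1CC=C(C)[C@H](O[Si](C)(C)C(C)(C)C)[C@@H]1O[Si](CC)(CC)CC | intermediate
14 | 4-methylpent-3-en-1-ol | CC(C)=CCCO | starting material
15 | 4-methylpent-3-enal | CC(C)=CCC=O | intermediate
16 | (8S)-1-O-TES-2-O-TBS-bisabola-3,7(14),10-triene-1,2,8-triol (O1, O2 and C7 cis on the ring) | C=C([C@@H](O)CC=C(C)C)[C@@H]1CC=C(C)[C@H](O[Si](C)(C)C(C)(C)C)[C@@H]1O[Si](CC)(CC)CC | intermediate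
17 | (8S)-2-O-TBS-bisabola-3,7(14),10-triene-1,2,8-triol (free OH on C1 and C8) | C=C([C@@H](O)CC=C(C)C)[C@@H]1CC=C(C)[C@H](O[Si](C)(C)C(C)(C)C)[C@@H]1O | intermediate
18 | 1,8-di-O-angeloyl-2-O-TBS derivative of the (8S)-triol | C=C([C@H](CC=C(C)C)OC(=O)/C(C)=C\C)[C@@H]1CC=C(C)[C@H](O[Si](C)(C)C(C)(C)C)[C@@H]1OC(=O)/C(C)=C\C | intermediate
19 | 1,8-di-O-angeloyl (8S)-triol with free C2 hydroxyl | C=C([C@H](CC=C(C)C)OC(=O)/C(C)=C\C)[C@@H]1CC=C(C)[C@H](O)[C@@H]1OC(=O)/C(C)=C\C | intermediate
20 | 3,4-epoxide of 19, epoxide oxygen cis to O2, O1 and C7 | C=C([C@H](CC=C(C)C)OC(=O)/C(C)=C\C)[C@@H]1C[C@@H]2O[C@]2(C)[C@H](O)[C@@H]1OC(=O)/C(C)=C\C | intermediate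
21 | 2-O-acetate of 20 (C10=C11 alkene still present) | C=C([C@H](CC=C(C)C)OC(=O)/C(C)=C\C)[C@@H]1C[C@@H]2O[C@]2(C)[C@H](OC(C)=O)[C@@H]1OC(=O)/C(C)=C\C | intermediate
22 | CNP0316628.1: 2-O-acetyl-1,8-di-O-angeloyl-3,4:10,11-diepoxybisabol-7(14)-ene-1,2,8-triol, ring substituents all cis, 8S, 10S | C=C([C@H](C[C@@H]1OC1(C)C)OC(=O)/C(C)=C\C)[C@@H]1C[C@@H]2O[C@]2(C)[C@H](OC(C)=O)[C@@H]1OC(=O)/C(C)=C\C | target

Total step count: 16. Longest linear sequence: 14 steps (steps 1, 2, 4–8 and 10–16, from 4-iodotoluene).

Steps most likely to fail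

Step 5. The vinyl radical may be reduced, or may abstract the C2 hydrogen through a 1,5-shift, before it closes the ring; hydrogen may also be delivered to C3 of the allyl radical, and the diene may dimerise on heating. The fallback sets out from 3 and comes back at 11. It swaps the vinyl radical for a saturated one-carbon radical and adds C14 afterwards. Diol 3 is silylated on O1 with commercial (bromomethyl)chlorodimethylsilane and capped with TBSOTf as in step 4, giving the bromomethylsilyl bis-ether F1. Bu3SnH/AIBN then closes the cis-fused oxasilolane F2 through the less reactive α-silylmethyl radical (the classical bromomethylsilyl ether cyclisation). Tamao oxidation gives the cis hydroxymethyl alcohol F3, and TESCl/imidazole gives the bis-TES ether F4. Swern conditions cleave and oxidise only the primary TES ether, giving the aldehyde F5. MeMgBr adds to give the carbinol F6 (both C7 epimers, which does not matter), and Dess–Martin oxidation returns the methyl ketone 11.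

Step 10. Facial selectivity at the aldehyde may be poor if ligand control opposes the bias of the neighbouring C6 centre, and the β,γ-unsaturated aldehyde may isomerise into conjugation. The fallback sets out from 13 (with 15) and comes back at 16. The coupling is run without the chiral ligand (CrCl2, NiCl2 cat., DMF), and the product is accepted as a mixture of 16 and its (8R)-epimer F7. The mixture is oxidised with buffered Dess–Martin periodinane to the enone F8. Corey–Bakshi–Shibata reduction (oxazaborolidine enantiomer chosen for the 8S alcohol, catecholborane, −78 °C) then sets C8 by reagent control and returns 16.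

Step 12. The activated acid may isomerise from Z to E during the slow acylation of the crowded C1 hydroxyl, and esterification may stay incomplete. The fallback sets out from 17 and comes back at 18. It makes the ester bonds first and the Z alkenes afterwards. Both hydroxyls of 17 are acylated with 2-[bis(2,2,2-trifluoroethoxy)phosphoryl]propanoic acid (DCC, DMAP) to give the bis-phosphonopropionate F9. A double Still–Gennari olefination with acetaldehyde (KN(SiMe3)2, 18-crown-6, THF, −78 °C) then forms both (Z)-2-methylbut-2-enoates under kinetic control and gives 18.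

Further compounds
F1 | step 5 | O1-[(bromomethyl)dimethylsilyl] O2-TBS bis-ether of diol 3 | C1=CC=C(C)[C@H](O[Si](C)(C)C(C)(C)C)[C@@H]1O[Si](C)(C)CBr
F2 | step 5 | cis-fused 1,2-oxasilolane with saturated C7H2 (O2-TBS) | C1[C@@H]2CC=C(C)[C@H](O[Si](C)(C)C(C)(C)C)[C@@H]2O[Si]1(C)C
F3 | step 5 | cis C6-hydroxymethyl C1-alcohol (O2-TBS) | OC[C@@H]1CC=C(C)[C@H](O[Si](C)(C)C(C)(C)C)[C@@H]1O
F4 | step 5 | bis-TES ether of F3 | CC[Si](CC)(CC)OC[C@@H]1CC=C(C)[C@H](O[Si](C)(C)C(C)(C)C)[C@@H]1O[Si](CC)(CC)CC
F5 | step 5 | C7 aldehyde (O1-TES, O2-TBS) | O=C[C@@H]1CC=C(C)[C@H](O[Si](C)(C)C(C)(C)C)[C@@H]1O[Si](CC)(CC)CC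
F6 | step 5 | C7 methyl carbinol, both C7 epimers (O1-TES, O2-TBS) | CC(O)[C@@H]1CC=C(C)[C@H](O[Si](C)(C)C(C)(C)C)[C@@H]1O[Si](CC)(CC)CC
F7 | step 10 | (8R)-epimer of 16 | C=C([C@H](O)CC=C(C)C)[C@@H]1CC=C(C)[C@H](O[Si](C)(C)C(C)(C)C)[C@@H]1O[Si](CC)(CC)CC
F8 | step 10 | C8 enone (O1-TES, O2-TBS) | C=C(C(=O)CC=C(C)C)[C@@H]1CC=C(C)[C@H](O[Si](C)(C)C(C)(C)C)[C@@H]1O[Si](CC)(CC)CC
F9 | step 12 | C1,C8-bis{2-[bis(2,2,2-trifluoroethoxy)phosphoryl]propanoate} of 17 | C=C([C@H](CC=C(C)C)OC(=O)C(C)P(=O)(OCC(F)(F)F)OCC(F)(F)F)[C@@H]1CC=C(C)[C@H](O[Si](C)(C)C(C)(C)C)[C@@H]1OC(=O)C(C)P(=O)(OCC(F)(F)F)OCC(F)(F)F
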